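**Slow solid.** The slowness of the solid substrate shaped my reckoning.

| setting | violet | teal | ochre | south-west | west |
|---|---|---|---|---|---|
| solid substrate | 10 mM | 10 mM | 6.9 mM | 6.0 mM | 10 mM |
| acid | 0.024 mM | 0.088 mM | 0.030 mM | 0.100 mM | 0.0300 mM |
| temperature | 95 °C | 106 °C | 95 °C | 100 °C | 100 °C |
| remark | run made earlier | run made earlier | run made earlier |  |  |
| time |  |  |  | 1.5 min | 2.5 min |

| run | time / s | target / % | solid substrate / % |
|---|---|---|---|
| violet | 10.0 | 0 | 99.2 |
| violet | 15.0 | 0 | 98.7 |
| violet | 30.0 | 0.6 | 96.9 |
| violet | 60.0 | 3.7 | 92.1 |
| violet | 120 | 10.8 | 86.1 |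
| teal | 10.0 | 0.5 | 99.0 |
| teal | 25.0 | 0.9 | 96.5 |
| teal | 50.0 | 5.2 | 93.8 |
| teal | 80.0 | 7.7 | 91.6 |
| teal | 120 | 12.0 | 86.0 |
| ochre | 20.0 | 0.5 | 96.8 |
| ochre | 40.0 | 2.5 | 93.0 |
| ochre | 60.0 | 5.0 | 91.1 |
| ochre | 80.0 | 8.0 | 86.4 |
| ochre | 120 | 16.3 | 81.4 |

(scatter of a reading: 0.5 percentage points)

- acid is the free proton; pH is minus the decimal logarithm of its molar concentration
- as a solid, counted per litre of solution: solid substrate
- the numbers in the tables scatter with a standard deviation of 0.5 percentage points
- what may be going on: starting material + acid -> weak acid + acid + target; weak acid <-> conjugate base + acid; starting material -> weak acid + target; solid substrate <-> starting material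
- at the start none of the solid substrate is in solution
- what has only dissolved of solid substrate counts as not reacted

- the winner by amount of target, in percent of the solid substrate charged; "neither" if no more than 2 percentage points parts them (south-west / west / neither)
- how much target is there at the end, in percent of the solid substrate charged: south-west
- how much target is there at the end, in percent of the solid substrate charged: west

By the last reading the solid had gone at 0.0117 mM s⁻¹ in teal and 0.0107 mM s⁻¹ in ochre. Violet gave the figure I carried, the feed rate, the concentration leaving the solid each second: 0.0116 mM s⁻¹. It is a reading, with its scatter.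

**Two times.** I compared the run time with the emptying time, which is the charge over the feed rate. Their ratio is the share of the charge that has left the solid. South-west had 1.5 min against 8.63 min, and west had 2.5 min against 14.4 min. The ratios were 17.4% and 17.4%, a symmetric pair, so I started from no winner.

**The gap.** Target trailed the solid lost by 3.1 percentage points in violet and 2 points in teal. West's acid lay near violet's and south-west's near teal's. Both gaps were percent of a 10 mM charge. West has that charge, so I reckoned 14.3% for west. Teal's gap was 0.200 mM, which is 3.3 points of south-west's 6.0 mM, so I reckoned 14.1% for south-west.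

**The forecast.** It said neither, with 13.8% (11.5% to 16.5%) for south-west and 14.8% (13% to 17%) for west, holding that “dissolution appears to limit the process”. Its figures differed from mine, but both put west higher.

**The result.** The flasks gave neither: 14.6% in south-west and 14.9% in west.

    starting material + acid → weak acid + acid + target (k = 550 M⁻¹ s⁻¹, Ea = 37.0 kJ mol⁻¹)
    weak acid ⇌ conjugate base + acid, settled at all times (K = 7.90 × 10⁻⁶ M, ΔH = −17.0 kJ mol⁻¹)
    starting material → weak acid + target (k = 0.00350 s⁻¹, Ea = 99.0 kJ mol⁻¹)
    solid substrate ⇌ starting material, rate k4*(cs4 - [starting material]) while solid is left; crystals form when [starting material] > cs4 (solubility = 3.20 mM, k = 0.00370 s⁻¹)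
    (constants at 100 °C)

In west at 1.25 min, starting material had a half-life of 0.26 min by the step with acid, against an emptying time of 14.4 min. That is the picture of dissolution as the rate-limiting step.

**Second flask.** West left until 6.0 min has a ratio of 41.7%, and less violet's gap that gives 38.6%. The computed target was 39.3%.

The runs come from a simulation with constants of no real substance; the scatter is artificial.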